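**Retrosynthetic overview**

1. The target (15) comes from its bis-MOM ether 14 by acetal cleavage in the last step.
2. 14 is cut at the oxepine C10–C11 bond and at the pyran O–CMe2 bond (dibenzo[b,f]oxepine numbering, C10 carries the pyran oxygen). This leads back to the acyclic diaryl ether 11, with a formyl group on ring A and a 4-methylpent-3-en-1-ynyl arm on ring B.
3. Enabling feature: the pyran ring O–C(Me)2–CH=CH–C11=C10 is the closed valence tautomer of the Z-1-oxatriene O=C10–C11=CH–CH=CMe2, which is the H/acyl adduct of an aryl enyne. The diaryl ether oxygen, ortho to the formyl group on ring A and to the enyne on ring B, acts as a seven-ring tether and as a chelating donor for rhodium.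
4. 11 comes from diaryl ether 5 by Stille prenylation, Ohira–Bestmann alkynylation, Sonogashira coupling and nitrile reduction. 5 comes from SNAr of phenol 2 with fluoronitrile 4; the nitrile masks the ring A aldehyde, so two formyl groups never coexist.
5. Ring order: rings A and B are bought as benzene rings (3 and 1); the oxepine ring and then the pyran ring are both formed in step 8.

Key step: step 8

Remark on the chemistry: the target has no stereocentre, so the only stereochemical element in the route is the geometry of the exocyclic C11=CH bond in step 8.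

**Route**

Step 1
Reactants: 1 5-bromo-2,4-dihydroxybenzaldehyde
Product: 2 5-bromo-2-hydroxy-4-(methoxymethoxy)benzaldehyde
Conditions: MOMCl (1.05 equiv), K2CO3, acetone, 0 °C to rt
Reagents that add atoms: chloromethyl methyl ether (MOMCl), COCCl
Why: Phenol O-alkylation (Williamson type); the 4-hydroxyl, para to the formyl group and not hydrogen-bonded, is the more acidic and more nucleophilic phenol, whereas the 2-hydroxyl is held in a hydrogen bond to the aldehyde, so one equivalent of reagent should protect O-4 only.

Step 2
Reactants: 3 2-fluoro-4-hydroxybenzonitrile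
Product: 4 2-fluoro-4-(methoxymethoxy)benzonitrile
Conditions: MOMCl, K2CO3, acetone, rt
Reagents that add atoms: chloromethyl methyl ether (MOMCl), COCCl
Why: Phenol O-alkylation; the phenoxide is the only nucleophilic site and the fluoride is not displaced at room temperature.

Step 3
Reactants: 2 5-bromo-2-hydroxy-4-(methoxymethoxy)benzaldehyde; 4 2-fluoro-4-(methoxymethoxy)benzonitrile
Product: 5 2-[4-bromo-2-formyl-5-(methoxymethoxy)phenoxy]-4-(methoxymethoxy)benzonitrile
Conditions: K2CO3, DMSO, 100 °C
Reagents that add atoms: none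
Why: Nucleophilic aromatic substitution (SNAr, addition–elimination); the fluoride ortho to the nitrile is displaced by the phenoxide of 2 through a nitrile-stabilised Meisenheimer intermediate, and the MOM ethers, aryl bromide and aldehyde are inert to carbonate.

Step 4
Reactants: 5 2-[4-bromo-2-formyl-5-(methoxymethoxy)phenoxy]-4-(methoxymethoxy)benzonitrile; 6 tributyl(3-methylbut-2-en-1-yl)stannane
Product: 7 2-[2-formyl-5-(methoxymethoxy)-4-(3-methylbut-2-en-1-yl)phenoxy]-4-(methoxymethoxy)benzonitrile
Conditions: Pd(PPh3)4 (5 mol%), CsF (2 equiv), DMF, 90 °C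
Reagents that add atoms: none
Why: Stille cross-coupling; zerovalent palladium inserts into the aryl bromide, fluoride-assisted transmetalation follows, and reductive elimination at the unsubstituted allyl terminus should give the linear prenyl arene while aldehyde, nitrile and MOM ethers are untouched.

Step 5
Reactants: 7 2-[2-formyl-5-(methoxymethoxy)-4-(3-methylbut-2-en-1-yl)phenoxy]-4-(methoxymethoxy)benzonitrile
Product: 8 2-[2-ethynyl-5-(methoxymethoxy)-4-(3-methylbut-2-en-1-yl)phenoxy]-4-(methoxymethoxy)benzonitrile
Conditions: dimethyl (1-diazo-2-oxopropyl)phosphonate, K2CO3, MeOH/THF, 0 °C to rt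
Reagents that add atoms: dimethyl (1-diazo-2-oxopropyl)phosphonate (Ohira–Bestmann reagent), COP(=O)(OC)C(=[N+]=[N-])C(C)=O
Why: Seyferth–Gilbert homologation in its Ohira–Bestmann form; the diazomethylphosphonate anion released by methanolysis olefinates the only aldehyde and the diazoalkene loses N2 with 1,2-hydride shift to give the terminal alkyne, conditions that the nitrile and the MOM ethers tolerate.

Step 6
Reactants: 8 2-[2-ethynyl-5-(methoxymethoxy)-4-(3-methylbut-2-en-1-yl)phenoxy]-4-(methoxymethoxy)benzonitrile; 9 1-bromo-2-methylprop-1-ene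
Product: 10 4-(methoxymethoxy)-2-[5-(methoxymethoxy)-4-(3-methylbut-2-en-1-yl)-2-(4-methylpent-3-en-1-yn-1-yl)phenoxy]benzonitrile
Conditions: PdCl2(PPh3)2 (3 mol%), CuI (6 mol%), Et3N, THF, 50 °C
Reagents that add atoms: none
Why: Sonogashira coupling of the terminal alkyne with the alkenyl bromide (copper acetylide transmetalation to the alkenyl palladium bromide, then reductive elimination) should give the conjugated enyne, and the substrate has no other halide to compete.

Step 7
Reactants: 10 4-(methoxymethoxy)-2-[5-(methoxymethoxy)-4-(3-methylbut-2-en-1-yl)-2-(4-methylpent-3-en-1-yn-1-yl)phenoxy]benzonitrile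
Product: 11 4-(methoxymethoxy)-2-[5-(methoxymethoxy)-4-(3-methylbut-2-en-1-yl)-2-(4-methylpent-3-en-1-yn-1-yl)phenoxy]benzaldehyde
Conditions: i-Bu2AlH (DIBAL-H, 1.2 equiv), CH2Cl2, −78 °C; then aq. potassium sodium tartrate, rt
Reagents that add atoms: water, O
Why: Partial reduction of a nitrile by i-Bu2AlH stops at the N-aluminated aldimine at low temperature and hydrolysis on work-up gives the aldehyde, while alkyne, alkenes and MOM ethers are not attacked at −78 °C.

Step 8
Reactants: 11 4-(methoxymethoxy)-2-[5-(methoxymethoxy)-4-(3-methylbut-2-en-1-yl)-2-(4-methylpent-3-en-1-yn-1-yl)phenoxy]benzaldehyde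
Product: 14 bis(methoxymethyl) ether of the target, via E-dienone 12 (not isolated), via Z-dienone 13 (not isolated)
Conditions: [Rh(cod)2]BF4 (10 mol%), dppe (10 mol%), degassed ClCH2CH2Cl (0.01 M), 70 °C; then fac-Ir(ppy)3 (1 mol%), 450 nm LED, 25 °C, same flask
Reagents that add atoms: none
Why: Proposed new method: the formyl C–H bond of 11 should add oxidatively to the cationic monovalent rhodium centre, helped by chelation through the diaryl ether oxygen ortho to the formyl group, and syn hydrometalation of the tethered aryl alkyne followed by C–C reductive elimination should form the C10–C11 bond and give E-dienone 12; the closest known reaction types are the rhodium-catalysed intramolecular alkyne hydroacylation that gives α-alkylidene cycloalkanones and the ether-chelation-assisted intramolecular olefin hydroacylation that gives seven-membered benzo-fused ketones. Triplet energy transfer from photoexcited fac-Ir(ppy)3 should then twist the exocyclic C11=CH bond, as in the sensitised E-to-Z isomerisation of cinnamates and of ionone-type dienones, and deliver Z-dienone 13, a 1-oxatriene with the carbonyl oxygen and the CMe2 terminus on the same side. Dienone 13 should close at once by a thermal disrotatory oxa-6π electrocyclisation that forms the O–CMe2 bond, the normal fate of a cis-dienone with a gem-dimethyl terminus. Ring closures: the oxepine ring by 7-exo-dig delivery of the acyl carbon to the proximal alkyne carbon, the pyran ring by 6π electrocyclisation. No stereocentre is created; the one stereochemical element, the geometry at C11=CH, comes out E from the syn addition and is corrected by the light stage, and since only 13 cyclises and the closure is irreversible the photostationary mixture should drain to 14. The step needs acyl transfer to the proximal (7-exo) and not the distal (8-endo) alkyne carbon and alkyne insertion ahead of decarbonylation; the short diaryl ether tether secures the first and the chelating ether oxygen together with the reactive conjugated alkyne the second.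

Step 9
Reactants: 14 bis(methoxymethyl) ether of the target
Product: 15 target
Conditions: Me3SiOTf (4 equiv), 2,2′-bipyridyl (6 equiv), CH3CN, 0 °C to rt; then H2O
Reagents that add atoms: none
Why: Lewis-acid cleavage of aryl MOM acetals; the silyl triflate buffered by 2,2′-bipyridyl should convert both aryl MOM ethers into aryl silyl ethers through a pyridinium-type intermediate and water then hydrolyses them, so no free protic acid meets the enol-ether pyran or the ortho-prenyl phenol.

**Compound list**

1 | 5-bromo-2,4-dihydroxybenzaldehyde | O=Cc1cc(Br)c(O)cc1O | starting material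
2 | 5-bromo-2-hydroxy-4-(methoxymethoxy)benzaldehyde | O=Cc1cc(Br)c(OCOC)cc1O | intermediate
3 | 2-fluoro-4-hydroxybenzonitrile | N#Cc1ccc(O)cc1F | starting material
4 | 2-fluoro-4-(methoxymethoxy)benzonitrile | N#Cc1ccc(OCOC)cc1F | intermediate
5 | 2-[4-bromo-2-formyl-5-(methoxymethoxy)phenoxy]-4-(methoxymethoxy)benzonitrile | N#Cc1ccc(OCOC)cc1Oc1cc(OCOC)c(Br)cc1C=O | intermediate
6 | tributyl(3-methylbut-2-en-1-yl)stannane | CCCC[Sn](CCCC)(CCCC)CC=C(C)C | starting material
7 | 2-[2-formyl-5-(methoxymethoxy)-4-(3-methylbut-2-en-1-yl)phenoxy]-4-(methoxymethoxy)benzonitrile | N#Cc1ccc(OCOC)cc1Oc1cc(OCOC)c(CC=C(C)C)cc1C=O | intermediate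
8 | 2-[2-ethynyl-5-(methoxymethoxy)-4-(3-methylbut-2-en-1-yl)phenoxy]-4-(methoxymethoxy)benzonitrile | N#Cc1ccc(OCOC)cc1Oc1cc(OCOC)c(CC=C(C)C)cc1C#C | intermediate
9 | 1-bromo-2-methylprop-1-ene | CC(C)=CBr | starting material
10 | 4-(methoxymethoxy)-2-[5-(methoxymethoxy)-4-(3-methylbut-2-en-1-yl)-2-(4-methylpent-3-en-1-yn-1-yl)phenoxy]benzonitrile | N#Cc1ccc(OCOC)cc1Oc1cc(OCOC)c(CC=C(C)C)cc1C#CC=C(C)C | intermediate
11 | 4-(methoxymethoxy)-2-[5-(methoxymethoxy)-4-(3-methylbut-2-en-1-yl)-2-(4-methylpent-3-en-1-yn-1-yl)phenoxy]benzaldehyde | O=Cc1ccc(OCOC)cc1Oc1cc(OCOC)c(CC=C(C)C)cc1C#CC=C(C)C | intermediate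
12 | E-dienone, not isolated: (11E)-3,7-bis(methoxymethoxy)-2-(3-methylbut-2-en-1-yl)-11-(3-methylbut-2-en-1-ylidene)dibenzo[b,f]oxepin-10(11H)-one | CC(C)=C/C=C1\c2cc(CC=C(C)C)c(OCOC)cc2Oc2cc(OCOC)ccc2C1=O | intermediate
13 | Z-dienone, not isolated: (11Z)-3,7-bis(methoxymethoxy)-2-(3-methylbut-2-en-1-yl)-11-(3-methylbut-2-en-1-ylidene)dibenzo[b,f]oxepin-10(11H)-one | CC(C)=C/C=C1/c2cc(CC=C(C)C)c(OCOC)cc2Oc2cc(OCOC)ccc2C1=O | intermediate
14 | 2,2-dimethyl-2H-pyran fused across C10=C11 of 3,7-bis(methoxymethoxy)-2-(3-methylbut-2-en-1-yl)dibenzo[b,f]oxepine, pyran oxygen on C10 | CC(C)=CCc1cc2c(cc1OCOC)Oc1cc(OCOC)ccc1C1=C2C=CC(C)(C)O1 | intermediate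
15 | target | CC(C)=CCc1cc2c(cc1O)Oc1cc(O)ccc1C1=C2C=CC(C)(C)O1 | target

**Step count and risks**

Total steps: 9. Longest linear sequence: 8 steps (1 → 2 → 5 → 7 → 8 → 10 → 11 → 14 → 15).

Steps most likely to fail:

Step 8 (proposed new method). The acyl rhodium hydride may lose carbon monoxide before the alkyne inserts, or the acyl group may be delivered to the distal alkyne carbon, so that the seven-membered ketone is not formed. Fallback with known chemistry, starting from 11: a nickel-catalysed reductive aldehyde–alkyne cyclisation (Ni(cod)2, PBu3, Et3B, toluene, rt) proceeds by oxidative cyclisation on zerovalent nickel, ethyl transfer from boron, β-hydride elimination and C–H reductive elimination. It should give the racemic allylic alcohol (11E)-3,7-bis(methoxymethoxy)-2-(3-methylbut-2-en-1-yl)-11-(3-methylbut-2-en-1-ylidene)-10,11-dihydrodibenzo[b,f]oxepin-10-ol F1. Oxidation with MnO2 (CH2Cl2, rt) should then give E-dienone 12 as an isolated compound. The fallback rejoins the route at 12, which the light stage of step 8 alone (fac-Ir(ppy)3, 450 nm LED, degassed ClCH2CH2Cl) should carry to 14.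

Step 9. During acetal cleavage the enol-ether double bond of the pyran may be protonated and opened, or the freed phenol may add to the neighbouring prenyl alkene under acid and close a chroman. Fallback that changes the protecting groups before the sensitive ring system exists, starting from 11: MOM removal (HCl, MeOH/THF, rt) should give the bisphenol 4-hydroxy-2-[5-hydroxy-4-(3-methylbut-2-en-1-yl)-2-(4-methylpent-3-en-1-yn-1-yl)phenoxy]benzaldehyde F2. Acetylation (Ac2O, pyridine, rt) should give the diacetate 4-acetoxy-2-[5-acetoxy-4-(3-methylbut-2-en-1-yl)-2-(4-methylpent-3-en-1-yn-1-yl)phenoxy]benzaldehyde F3. The conditions of step 8 should then lead through the E-dienone diacetate F4 and the Z-dienone diacetate F5, neither isolated, to the target's diacetate F6. Methanolysis (K2CO3, MeOH, 0 °C) comes back to the route at 15.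

Step 4. The allyl unit may be transferred through its substituted terminus (reverse-prenyl isomer), or oxidative addition into the electron-rich, ortho-substituted aryl bromide may be slow. Fallback by allylation and cross-metathesis, starting from 5: Suzuki–Miyaura coupling with allylboronic acid pinacol ester (Pd(dppf)Cl2, K2CO3, dioxane/H2O, 80 °C) should give the allyl arene 2-[2-formyl-5-(methoxymethoxy)-4-(prop-2-en-1-yl)phenoxy]-4-(methoxymethoxy)benzonitrile F7, where allyl regiochemistry is not an issue. Olefin cross-metathesis with excess 2-methylbut-2-ene (second-generation Grubbs catalyst, CH2Cl2, 40 °C) comes back to the route at 7.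

**Further compounds**

F1 | step 8 | (11E)-3,7-bis(methoxymethoxy)-2-(3-methylbut-2-en-1-yl)-11-(3-methylbut-2-en-1-ylidene)-10,11-dihydrodibenzo[b,f]oxepin-10-ol (racemic) | CC(C)=C/C=C1\c2cc(CC=C(C)C)c(OCOC)cc2Oc2cc(OCOC)ccc2C1O
F2 | step 9 | 4-hydroxy-2-[5-hydroxy-4-(3-methylbut-2-en-1-yl)-2-(4-methylpent-3-en-1-yn-1-yl)phenoxy]benzaldehyde | O=Cc1ccc(O)cc1Oc1cc(O)c(CC=C(C)C)cc1C#CC=C(C)C
F3 | step 9 | 4-acetoxy-2-[5-acetoxy-4-(3-methylbut-2-en-1-yl)-2-(4-methylpent-3-en-1-yn-1-yl)phenoxy]benzaldehyde | O=Cc1ccc(OC(C)=O)cc1Oc1cc(OC(C)=O)c(CC=C(C)C)cc1C#CC=C(C)C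
F4 | step 9 | E-dienone diacetate: (11E)-3,7-diacetoxy-2-(3-methylbut-2-en-1-yl)-11-(3-methylbut-2-en-1-ylidene)dibenzo[b,f]oxepin-10(11H)-one | CC(C)=C/C=C1\c2cc(CC=C(C)C)c(OC(C)=O)cc2Oc2cc(OC(C)=O)ccc2C1=O
F5 | step 9 | Z-dienone diacetate: (11Z)-3,7-diacetoxy-2-(3-methylbut-2-en-1-yl)-11-(3-methylbut-2-en-1-ylidene)dibenzo[b,f]oxepin-10(11H)-one | CC(C)=C/C=C1/c2cc(CC=C(C)C)c(OC(C)=O)cc2Oc2cc(OC(C)=O)ccc2C1=O
F6 | step 9 | diacetate of the target | CC(C)=CCc1cc2c(cc1OC(C)=O)Oc1cc(OC(C)=O)ccc1C1=C2C=CC(C)(C)O1
F7 | step 4 | 2-[2-formyl-5-(methoxymethoxy)-4-(prop-2-en-1-yl)phenoxy]-4-(methoxymethoxy)benzonitrile | N#Cc1ccc(OCOC)cc1Oc1cc(OCOC)c(CC=C)cc1C=O
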